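**Strategy.** The seven-membered ring (ring B) is disconnected across its cis-2-ene-1,5-diol unit C8(O)–C7=C6(Me)–C5–C4(O) (octahydroazulene numbering). The two carbinol carbons sit on adjacent carbons of the cyclopentane (ring A), so ring B is a [4+3] annulation product of a cyclopentane-1,2-dicarbaldehyde and a chiral 2-methylallyl 1,3-diboron reagent. One pot forms C7–C8 and C4–C5, closes ring B, and sets both carbinol centres and the ring (Z)-alkene by two successive allylborations, the second intramolecular. The precursor is a trans-dialdehyde carrying the quaternary methyl, the silylated tertiary carbinol and the isopropyl group. It is made by asymmetric Diels–Alder reaction, ozonolysis and a proline aldol ring contraction.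

Key step: step 7

Assumption: the (S)-oxazaborolidinium catalyst of step 2 is taken to leave the Re face at C2 of methacrolein open, as with other 2-substituted acroleins, giving (S)-5; if the sense is opposite, its enantiomer is used.

Step 1
Reactants: 1 3-methylbut-1-yne; 2 ethylene
Product: 3 2-(propan-2-yl)buta-1,3-diene
Conditions: second-generation Grubbs catalyst RuCl2(=CHPh)(PCy3)(H2IMes) (3 mol%), ethylene (4 atm), CH2Cl2, 23 °C
Reagents that add atoms: none
Why: Ethylene–alkyne cross enyne metathesis turns the terminal alkyne into a 2-substituted buta-1,3-diene and creates no stereocentre.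

Step 2
Reactants: 3 2-(propan-2-yl)buta-1,3-diene; 4 methacrolein
Product: 5 (1S)-1-methyl-4-(propan-2-yl)cyclohex-3-ene-1-carbaldehyde
Conditions: (S)-3,3-diphenyl-1-(2-methylphenyl)tetrahydro-1H,3H-pyrrolo[1,2-c][1,3,2]oxazaborole (10 mol%), HNTf2 (8 mol%), CH2Cl2, −78 → −40 °C
Reagents that add atoms: none
Why: Oxazaborolidinium-catalysed asymmetric Diels–Alder reaction, in which the 2-alkyl diene adds "para" to the coordinated enal and the catalyst exposes only the Re face at C2 of methacrolein, which sets the quaternary (S) centre.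

Step 3
Reactants: 5 (1S)-1-methyl-4-(propan-2-yl)cyclohex-3-ene-1-carbaldehyde
Product: 6 (4S)-4-(dimethoxymethyl)-4-methyl-1-(propan-2-yl)cyclohex-1-ene
Conditions: HC(OMe)3, MeOH, p-TsOH·H2O (2 mol%), 23 °C
Reagents that add atoms: trimethyl orthoformate COC(OC)OC; methanol CO
Why: Acid-catalysed acetalisation with orthoformate as water scavenger masks the neopentyl aldehyde as a bulky dimethoxymethyl group that later steers the aldol, and no stereocentre changes.

Step 4
Reactants: 6 (4S)-4-(dimethoxymethyl)-4-methyl-1-(propan-2-yl)cyclohex-1-ene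
Product: 7 (3S)-3-(dimethoxymethyl)-3,7-dimethyl-6-oxooctanal
Conditions: O3, NaHCO3, CH2Cl2, −78 °C; then PPh3, → 23 °C
Reagents that add atoms: ozone [O-][O+]=O
Why: Reductive ozonolysis cleaves the only C=C bond to unveil the 1,6-keto aldehyde without touching the quaternary centre.

Step 5
Reactants: 7 (3S)-3-(dimethoxymethyl)-3,7-dimethyl-6-oxooctanal
Product: 8 (1R,2R,5S)-5-(dimethoxymethyl)-2-hydroxy-5-methyl-2-(propan-2-yl)cyclopentane-1-carbaldehyde
Conditions: (R)-proline (30 mol%), DMSO, 23 °C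
Reagents that add atoms: none
Why: Proline enamine catalysis (intramolecular 5-enolexo aldol addition of an aldehyde to a ketone), in which only the CH2CHO arm can form an enamine, the acid-directed transition state should place the new hydroxyl cis to the formyl group, and the enamine face favoured by (R)-proline is also the one anti to the dimethoxymethyl group, which sets C1 and C2 of 8.

Step 6
Reactants: 8 (1R,2R,5S)-5-(dimethoxymethyl)-2-hydroxy-5-methyl-2-(propan-2-yl)cyclopentane-1-carbaldehyde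
Product: 11 (1S,2R,3R)-1-methyl-3-(propan-2-yl)-3-[(triethylsilyl)oxy]cyclopentane-1,2-dicarbaldehyde, via silyl ether acetal 9 (not isolated), via lutidinium salt 10 (not isolated)
Conditions: Et3SiOTf (3.5 equiv), 2,6-lutidine (5 equiv), CH2Cl2, −78 → 0 °C; then H2O, 23 °C
Reagents that add atoms: triethylsilyl trifluoromethanesulfonate CC[Si](CC)(CC)OS(=O)(=O)C(F)(F)F; water O
Why: Silyl triflate/2,6-lutidine silylates the hindered tertiary alcohol and, in the same medium, converts the dimethyl acetal into a pyridinium N,O-acetal that water hydrolyses to the aldehyde (chemoselective acetal cleavage that spares silyl ethers), with no stereocentre touched.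

Step 7
Reactants: 11 (1S,2R,3R)-1-methyl-3-(propan-2-yl)-3-[(triethylsilyl)oxy]cyclopentane-1,2-dicarbaldehyde; 12 4,4,5,5-tetramethyl-2-(2-methylprop-1-en-1-yl)-1,3,2-dioxaborolane; 13 (+)-B-chlorodiisopinocampheylborane (from (−)-α-pinene)
Product: 16 (3R,3aS,4S,8R,8aS)-6,8a-dimethyl-3-(propan-2-yl)-3-[(triethylsilyl)oxy]-1,2,3,3a,4,5,8,8a-octahydroazulene-4,8-diol, via borylallylborane 14 (not isolated), via monoadduct borinate 15 (not isolated)
Conditions: 12, lithium 2,2,6,6-tetramethylpiperidide, THF, −78 °C; 13, −78 → 0 °C; slow addition to 11, Et2O (0.02 M), −78 °C; then 23 → 40 °C; NaOH, H2O2, 0 °C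
Reagents that add atoms: none
Why: Proposed new method: γ-deprotonation of 12, B-trapping by 13 and reversible 1,3-boratropic shifts should give the (E)-γ-boryl-β-methylallylborane 14, whose chair allylboration of the less shielded formyl group on the quaternary carbon gives the anti α-boryl-β-boryloxy allylboronate 15; on warming, 15 transfers its allyl terminus to the remaining formyl group through a B–O-bridged boat transition state and releases the ring alkene. The closest known reaction types are the one-pot double allylboration of two aldehydes with γ-boryl allylboranes (1,5-diol synthesis), here made intramolecular in its second stage, and the tandem double allylation of 1,4-dicarbonyls with bis(boronates). Ring B is closed by 7-exo-trig allyl transfer (SE2′) onto the formyl group, the tether spanning the boron-bearing α-carbon and the carbonyl carbon, so the alkene becomes endocyclic. C8 is set by the isopinocampheyl ligands (Re-face attack), the transient boron-bearing C7 by the (E)-geometry of 14, and C4 by delivery of boron to oxygen on the ring face that carried boron, so the two hydroxyls emerge cis. The step needs chemoselection between the formyl groups, secured by the all-cis Me/CHO/OSiEt3 crowding around the C2 formyl group of 11 and by slow addition of the reagent, and (Z)-selection in the second stage, secured by the ring.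

Step 8
Reactants: 16 (3R,3aS,4S,8R,8aS)-6,8a-dimethyl-3-(propan-2-yl)-3-[(triethylsilyl)oxy]-1,2,3,3a,4,5,8,8a-octahydroazulene-4,8-diol; 17 angelic acid; 18 2,4,6-trichlorobenzoyl chloride
Product: 20 (3R,3aS,4S,8R,8aS)-4-hydroxy-6,8a-dimethyl-3-(propan-2-yl)-3-[(triethylsilyl)oxy]-1,2,3,3a,4,5,8,8a-octahydroazulen-8-yl (2Z)-2-methylbut-2-enoate, via mixed anhydride 19 (not isolated)
Conditions: 17, 18, Et3N, toluene, 23 °C; then 16, 75 °C
Reagents that add atoms: none
Why: Yamaguchi esterification through the mixed anhydride transfers the angeloyl group without Z/E isomerisation, and the allylic C8 hydroxyl should react in preference to the C4 hydroxyl, which is screened by the adjacent triethylsilyl ether.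

Step 9
Reactants: 20 (3R,3aS,4S,8R,8aS)-4-hydroxy-6,8a-dimethyl-3-(propan-2-yl)-3-[(triethylsilyl)oxy]-1,2,3,3a,4,5,8,8a-octahydroazulen-8-yl (2Z)-2-methylbut-2-enoate
Product: 21 (3R,3aS,4S,8R,8aS)-3,4-dihydroxy-6,8a-dimethyl-3-(propan-2-yl)-1,2,3,3a,4,5,8,8a-octahydroazulen-8-yl (2Z)-2-methylbut-2-enoate
Conditions: HF·pyridine, pyridine, THF, 0 → 23 °C
Reagents that add atoms: none
Why: Fluoride-mediated desilylation of the tertiary silyl ether under buffered conditions leaves the angelate and the allylic system intact.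

Step 10
Reactants: 21 (3R,3aS,4S,8R,8aS)-3,4-dihydroxy-6,8a-dimethyl-3-(propan-2-yl)-1,2,3,3a,4,5,8,8a-octahydroazulen-8-yl (2Z)-2-methylbut-2-enoate; 22 4-methoxybenzoyl chloride
Product: 23 (3R,3aS,4S,8R,8aS)-3-hydroxy-6,8a-dimethyl-8-{[(2Z)-2-methylbut-2-enoyl]oxy}-3-(propan-2-yl)-1,2,3,3a,4,5,8,8a-octahydroazulen-4-yl 4-methoxybenzoate
Conditions: 22, 4-(dimethylamino)pyridine (0.2 equiv), Et3N, CH2Cl2, 23 °C
Reagents that add atoms: none
Why: Nucleophile-catalysed acylation with the acid chloride esterifies the secondary C4 hydroxyl, the tertiary C3 hydroxyl being inert, and completes the target.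

**Compound list**

1 | 3-methylbut-1-yne | CC(C)C#C | starting material
2 | ethylene | C=C | starting material
3 | 2-(propan-2-yl)buta-1,3-diene | C=CC(=C)C(C)C | intermediate
4 | methacrolein (2-methylprop-2-enal) | CC(=C)C=O | starting material
5 | (1S)-1-methyl-4-(propan-2-yl)cyclohex-3-ene-1-carbaldehyde | O=C[C@]1(C)CC=C(C(C)C)CC1 | intermediate
6 | (4S)-4-(dimethoxymethyl)-4-methyl-1-(propan-2-yl)cyclohex-1-ene | COC(OC)[C@]1(C)CC=C(C(C)C)CC1 | intermediate
7 | (3S)-3-(dimethoxymethyl)-3,7-dimethyl-6-oxooctanal | COC(OC)[C@](CCC(=O)C(C)C)(C)CC=O | intermediate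
8 | (1R,2R,5S)-5-(dimethoxymethyl)-2-hydroxy-5-methyl-2-(propan-2-yl)cyclopentane-1-carbaldehyde | O=C[C@@H]2[C@](C(OC)OC)(C)CC[C@@]2(O)C(C)C | intermediate
9 | (1R,2R,5S)-5-(dimethoxymethyl)-5-methyl-2-(propan-2-yl)-2-[(triethylsilyl)oxy]cyclopentane-1-carbaldehyde | O=C[C@@H]2[C@](C(OC)OC)(C)CC[C@@]2(O[Si](CC)(CC)CC)C(C)C | intermediate
10 | 1-{[(1S,2R,3R)-2-formyl-1-methyl-3-(propan-2-yl)-3-[(triethylsilyl)oxy]cyclopentyl](methoxy)methyl}-2,6-dimethylpyridinium triflate (N,O-acetal carbon undefined) | O=C[C@@H]2[C@](C(OC)[n+]3c(C)cccc3C)(C)CC[C@@]2(O[Si](CC)(CC)CC)C(C)C.[O-]S(=O)(=O)C(F)(F)F | intermediate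
11 | (1S,2R,3R)-1-methyl-3-(propan-2-yl)-3-[(triethylsilyl)oxy]cyclopentane-1,2-dicarbaldehyde | O=C[C@@H]2[C@](C=O)(C)CC[C@@]2(O[Si](CC)(CC)CC)C(C)C | intermediate
12 | 4,4,5,5-tetramethyl-2-(2-methylprop-1-en-1-yl)-1,3,2-dioxaborolane | CC(C)=CB1OC(C)(C)C(C)(C)O1 | starting material
13 | (+)-B-chlorodiisopinocampheylborane (isopinocampheyl groups from (−)-α-pinene) | ClB([C@H]1C[C@H]2C[C@@H]([C@@H]1C)C2(C)C)[C@H]1C[C@H]2C[C@@H]([C@@H]1C)C2(C)C | starting material
14 | (E)-[2-methyl-3-(4,4,5,5-tetramethyl-1,3,2-dioxaborolan-2-yl)prop-2-en-1-yl]diisopinocampheylborane | C/C(CB([C@H]1C[C@H]2C[C@@H]([C@@H]1C)C2(C)C)[C@H]1C[C@H]2C[C@@H]([C@@H]1C)C2(C)C)=C\B1OC(C)(C)C(C)(C)O1 | intermediate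
15 | diisopinocampheylborinate of (1R,2R)-1-{(1S,2R,3R)-2-formyl-1-methyl-3-(propan-2-yl)-3-[(triethylsilyl)oxy]cyclopentyl}-3-methyl-2-(4,4,5,5-tetramethyl-1,3,2-dioxaborolan-2-yl)but-3-en-1-ol | C=C(C)[C@@H](B1OC(C)(C)C(C)(C)O1)[C@@H](OB([C@H]4C[C@H]5C[C@@H]([C@@H]4C)C5(C)C)[C@H]6C[C@H]7C[C@@H]([C@@H]6C)C7(C)C)[C@@]3(C)CC[C@@](O[Si](CC)(CC)CC)(C(C)C)[C@@H]3C=O | intermediate
16 | (3R,3aS,4S,8R,8aS)-6,8a-dimethyl-3-(propan-2-yl)-3-[(triethylsilyl)oxy]-1,2,3,3a,4,5,8,8a-octahydroazulene-4,8-diol | O[C@@H]1C=C(C)C[C@H](O)[C@@H]2[C@]1(C)CC[C@@]2(O[Si](CC)(CC)CC)C(C)C | intermediate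
17 | angelic acid ((2Z)-2-methylbut-2-enoic acid) | C/C=C(/C)C(=O)O | starting material
18 | 2,4,6-trichlorobenzoyl chloride | O=C(Cl)c1c(Cl)cc(Cl)cc1Cl | starting material
19 | (2Z)-2-methylbut-2-enoic 2,4,6-trichlorobenzoic anhydride | C/C=C(/C)C(=O)OC(=O)c1c(Cl)cc(Cl)cc1Cl | intermediate
20 | (3R,3aS,4S,8R,8aS)-4-hydroxy-6,8a-dimethyl-3-(propan-2-yl)-3-[(triethylsilyl)oxy]-1,2,3,3a,4,5,8,8a-octahydroazulen-8-yl (2Z)-2-methylbut-2-enoate | C/C=C(/C)C(=O)O[C@@H]1C=C(C)C[C@H](O)[C@@H]2[C@]1(C)CC[C@@]2(O[Si](CC)(CC)CC)C(C)C | intermediate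
21 | (3R,3aS,4S,8R,8aS)-3,4-dihydroxy-6,8a-dimethyl-3-(propan-2-yl)-1,2,3,3a,4,5,8,8a-octahydroazulen-8-yl (2Z)-2-methylbut-2-enoate | C/C=C(/C)C(=O)O[C@@H]1C=C(C)C[C@H](O)[C@@H]2[C@]1(C)CC[C@@]2(O)C(C)C | intermediate
22 | 4-methoxybenzoyl chloride | COc1ccc(cc1)C(Cl)=O | starting material
23 | (3R,3aS,4S,8R,8aS)-3-hydroxy-6,8a-dimethyl-8-{[(2Z)-2-methylbut-2-enoyl]oxy}-3-(propan-2-yl)-1,2,3,3a,4,5,8,8a-octahydroazulen-4-yl 4-methoxybenzoate | C/C=C(/C)C(=O)O[C@@H]1C=C(C)C[C@H](OC(=O)c2ccc(OC)cc2)[C@@H]2[C@]1(C)CC[C@@]2(O)C(C)C | target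

Total step count: 10. Longest linear sequence: 10 steps (1 → 23).

**Steps most likely to fail**

Step 7 (key step). The first allylboration may fail to discriminate the two formyl groups, the boron-stabilised allyl anion may not be trapped cleanly, or the boat-shaped intramolecular allyl transfer may be slow enough for intermolecular oligomerisation to take over. The fallback builds ring B stepwise with known reactions. It sets out from silyl ether acetal 9, isolated by running step 6 with 1.1 equiv of Et3SiOTf at −78 °C. The free formyl group is methallylated with 2-methylallyl-diisopinocampheylborane (from (−)-Ipc2BOMe and 2-methylallylmagnesium chloride, Si-face attack) to give (1S)-1-[(1S,2R,5S)-5-(dimethoxymethyl)-5-methyl-2-(propan-2-yl)-2-[(triethylsilyl)oxy]cyclopentyl]-3-methylbut-3-en-1-ol F1. Et3SiOTf/2,6-lutidine followed by water silylates the new hydroxyl and cleaves the acetal to (1S,2S,3R)-1-methyl-2-{(1S)-3-methyl-1-[(triethylsilyl)oxy]but-3-en-1-yl}-3-(propan-2-yl)-3-[(triethylsilyl)oxy]cyclopentane-1-carbaldehyde F2. Ligand-controlled addition of divinylzinc Zn(CH=CH2)2 with 3-exo-morpholinoisoborneol gives the (1R)-prop-2-en-1-ol F3. Ring-closing metathesis with the second-generation Grubbs catalyst RuCl2(=CHPh)(PCy3)(H2IMes) closes the C6=C7 alkene to (3R,3aS,4S,8R,8aS)-6,8a-dimethyl-3-(propan-2-yl)-3,4-bis[(triethylsilyl)oxy]-1,2,3,3a,4,5,8,8a-octahydroazulen-8-ol F4. Yamaguchi angeloylation of its only free hydroxyl gives the angelate F5, and HF·pyridine removes both silyl groups, rejoining the route at 21.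

Step 5. The hindered isopropyl ketone may be a poor acceptor, so that enolisation of the ketone and attack on the aldehyde (the other aldol mode), or dehydration of the tertiary aldol, competes. The fallback sets out from 7. Pinnick oxidation (NaClO2, NaH2PO4, 2-methylbut-2-ene) gives (3S)-3-(dimethoxymethyl)-3,7-dimethyl-6-oxooctanoic acid F6. Nucleophile-catalysed aldol-lactonisation (p-TsCl, i-Pr2NEt, LiCl, 2-phenyl-3,4-dihydro-2H-pyrimido[2,1-b][1,3]benzothiazole as acyl-transfer catalyst) traps the aldolate as the cis-fused β-lactone (1R,2S,5R)-2-(dimethoxymethyl)-2-methyl-5-(propan-2-yl)-6-oxabicyclo[3.2.0]heptan-7-one F7. Reduction with i-Bu2AlH gives (1R,2S,3S)-3-(dimethoxymethyl)-2-(hydroxymethyl)-3-methyl-1-(propan-2-yl)cyclopentan-1-ol F8. Selective oxidation of the primary alcohol (TEMPO, PhI(OAc)2) returns to the route at 8.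

Step 8. Acylation may not discriminate the two secondary hydroxyls, or forcing conditions may isomerise the Z-alkene of the acyl group. The fallback replaces steric differentiation by a temporary bridge and sets out from 16. HF·pyridine gives (3R,3aS,4S,8R,8aS)-6,8a-dimethyl-3-(propan-2-yl)-1,2,3,3a,4,5,8,8a-octahydroazulene-3,4,8-triol F9. t-Bu2Si(OTf)2/2,6-lutidine ties the C3 and C4 hydroxyls (a 1,3-diol) into the di-tert-butylsilylene F10, leaving only the C8 hydroxyl. Yamaguchi angeloylation gives the silylene angelate F11, and HF·pyridine removes the silylene, rejoining the route at 21.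

**Further compounds**

F1 | step 7 | (1S)-1-[(1S,2R,5S)-5-(dimethoxymethyl)-5-methyl-2-(propan-2-yl)-2-[(triethylsilyl)oxy]cyclopentyl]-3-methylbut-3-en-1-ol | C=C(C)C[C@H](O)[C@@H]2[C@](C(OC)OC)(C)CC[C@@]2(O[Si](CC)(CC)CC)C(C)C
F2 | step 7 | (1S,2S,3R)-1-methyl-2-{(1S)-3-methyl-1-[(triethylsilyl)oxy]but-3-en-1-yl}-3-(propan-2-yl)-3-[(triethylsilyl)oxy]cyclopentane-1-carbaldehyde | C=C(C)C[C@H](O[Si](CC)(CC)CC)[C@@H]2[C@](C=O)(C)CC[C@@]2(O[Si](CC)(CC)CC)C(C)C
F3 | step 7 | (1R)-1-[(1S,2S,3R)-1-methyl-2-{(1S)-3-methyl-1-[(triethylsilyl)oxy]but-3-en-1-yl}-3-(propan-2-yl)-3-[(triethylsilyl)oxy]cyclopentyl]prop-2-en-1-ol | C=C(C)C[C@H](O[Si](CC)(CC)CC)[C@@H]2[C@]([C@H](O)C=C)(C)CC[C@@]2(O[Si](CC)(CC)CC)C(C)C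
F4 | step 7 | (3R,3aS,4S,8R,8aS)-6,8a-dimethyl-3-(propan-2-yl)-3,4-bis[(triethylsilyl)oxy]-1,2,3,3a,4,5,8,8a-octahydroazulen-8-ol | O[C@@H]1C=C(C)C[C@H](O[Si](CC)(CC)CC)[C@@H]2[C@]1(C)CC[C@@]2(O[Si](CC)(CC)CC)C(C)C
F5 | step 7 | (3R,3aS,4S,8R,8aS)-6,8a-dimethyl-3-(propan-2-yl)-3,4-bis[(triethylsilyl)oxy]-1,2,3,3a,4,5,8,8a-octahydroazulen-8-yl (2Z)-2-methylbut-2-enoate | C/C=C(/C)C(=O)O[C@@H]1C=C(C)C[C@H](O[Si](CC)(CC)CC)[C@@H]2[C@]1(C)CC[C@@]2(O[Si](CC)(CC)CC)C(C)C
F6 | step 5 | (3S)-3-(dimethoxymethyl)-3,7-dimethyl-6-oxooctanoic acid | COC(OC)[C@](CCC(=O)C(C)C)(C)CC(=O)O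
F7 | step 5 | (1R,2S,5R)-2-(dimethoxymethyl)-2-methyl-5-(propan-2-yl)-6-oxabicyclo[3.2.0]heptan-7-one | O=C1O[C@@]2(C(C)C)CC[C@](C)(C(OC)OC)[C@@H]12
F8 | step 5 | (1R,2S,3S)-3-(dimethoxymethyl)-2-(hydroxymethyl)-3-methyl-1-(propan-2-yl)cyclopentan-1-ol | OC[C@@H]2[C@](C(OC)OC)(C)CC[C@@]2(O)C(C)C
F9 | step 8 | (3R,3aS,4S,8R,8aS)-6,8a-dimethyl-3-(propan-2-yl)-1,2,3,3a,4,5,8,8a-octahydroazulene-3,4,8-triol | O[C@@H]1C=C(C)C[C@H](O)[C@@H]2[C@]1(C)CC[C@@]2(O)C(C)C
F10 | step 8 | 3,4-O-(di-tert-butylsilylene) derivative of F9 (C8 hydroxyl free) | O[C@@H]1C=C(C)C[C@H](O3)[C@@H]2[C@]1(C)CC[C@@]2(O[Si]3(C(C)(C)C)C(C)(C)C)C(C)C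
F11 | step 8 | 8-O-[(2Z)-2-methylbut-2-enoyl] derivative of F10 | C/C=C(/C)C(=O)O[C@@H]1C=C(C)C[C@H](O3)[C@@H]2[C@]1(C)CC[C@@]2(O[Si]3(C(C)(C)C)C(C)(C)C)C(C)C
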